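One question stands here, so I turn it round: what must the numbers show for the gas to keep pace with the acid set free, so that this flask loses no nucleophile to protonation?

- the concentration of nucleophile at which the part of the electrophile that has reacted at 8.0 h is just 80%, in M

electrophile 0.31 M; gas 29 mM (held); time 8.0 h

    electrophile + nucleophile ⇌ acid set free + product (K1 = 0.62, k1 = 1.1 L mol⁻¹ h⁻¹)
    nucleophile + acid set free ⇌ protonated nucleophile, settled at all times (K2 = 280 L mol⁻¹)
    acid set free + free base ⇌ salt of the base, settled at all times (K3 = 35000 L mol⁻¹)
    gas ⇌ free base, rate k4*(csat - [free base]) (k4 = 0.86 h⁻¹, csat = 29 mM)

- at the start none of free base is dissolved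
- the amount of nucleophile is what is sought; it is there from the start
- run time (flask): 8.0 h

Step 3 binds acid more strongly than step 2, so entering base takes up acid, and acid beyond that entry stays on the nucleophile. I divide the greatest rate of entry of base by the mean rate of acid wanted, and call the quotient the cover.

entry of base, k4·csat = 0.0249 M h⁻¹
mean rate of acid wanted = 0.0310 M h⁻¹
cover = 0.805

The opposite outcome needs a cover of at least 1, and this flask stands below that. So the nucleophile in this flask has three calls on it:

eaten by the electrophile = 0.248 M
holding the acid beyond the cover = 0.0485 M
left free, from a pseudo-first-order decay with the reverse step neglected, ln(1/(1 − part reacted))/(k1·t1) = 0.183 M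

My charge is their sum, 0.479 M.

The forecast is 0.47 M, less than mine, “with the reverse step a small correction”.

The simulation gives 0.451 M, less than my charge, and in this flask the passage of gas has 10% of its turnover behind it at 0.800 h. With a quarter more nucleophile, 88.1% of the electrophile has reacted at 8.0 h. The cover for that acid is 0.730, lower than before, and the acid beyond it comes by my reckoning to 0.0737 M.

The rate constants are assumed, and the outcome is calculated.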